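## Structural features

- The target is a trans-fused decalin. Ring A (C4–C5–C6–C7–C8–C9) and ring B (C4–C9–C10–C1–C2–C3) share the C4–C9 bond; C4 carries hydrogen on the α face and C9 an angular methyl on the β face (locants: C1 ester-bearing alkene carbon, C11 formyl carbon, C12 ester carbon).
- There are six stereocentres, (4R,5S,6S,8S,9S,10R) in these locants. Five are contiguous along C10–C9–C4–C5–C6 and the sixth, C8, is also bonded to C9. C5 and C9 are quaternary and their methyl groups are 1,3-syn-diaxial.
- Ring A holds an equatorial β-chloride at C6, next to C5 (β-methyl, α-(E)-CH2–CH=CH–CMe2OH chain), and an axial α-hydroxyl at C8 next to C9. Ring B holds the C1=C2 alkene conjugated with the methyl ester C12 and an equatorial β-formyl group C11 on C10.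
- Fragile points:
  - the C10 aldehyde is α-branched and allylic, so it epimerises or slips into conjugation easily, and its 10α-epimer would be trapped by the 8α-hydroxyl as a lactol;
  - a free C11 alcohol would lactonise onto C12;
  - the tertiary allylic alcohol ionises in acid;
  - C6 is a neopentyl-type carbon where substitution competes with elimination and 1,2-shift.
- The real difficulties are the two quaternary carbons in a 1,3-relation on a trans-decalin, the configured secondary chloride beside C5, and the two neighbouring carbonyl carbons C11 and C12 at different oxidation levels.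
- The key step exploits this pattern: a heteroatom at C6, a quaternary C5 with methyl and an unsaturated three-carbon branch, the trans C4–C9 fusion, the angular C9 methyl and a carbon substituent on C10. It is the imprint of a C5–C6 epoxide opened at C5 by the C4=C9 alkene, with the C9 cation captured by C10, closing ring A and ring B together.

## Logic of the disconnections

27 to 26. The C11–H bond of the aldehyde is traced back to a C11–S bond. The aldehyde is the most fragile group and is therefore released last, under neutral conditions; an alcohol at C11 is avoided because it would close onto C12. The forward step must stop at the aldehyde and spare the C12 ester, the chloride and the alkenes.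

26 to 24 and 25. The side-chain C=C bond is cut. The tertiary allylic alcohol would not survive chlorination or acid, whereas a bare allyl group is inert throughout. This reduces the six-carbon chain to three carbons plus commercial 25. The forward step must be (E)-selective and must react only at the monosubstituted alkene.

24 to 23 to 22. The C11–S bond comes from the C11 acid; the acid and the free C8 hydroxyl come from a tert-butyl ester and a silyl ether that fall together. The tert-butyl/methyl pair is what tells C11 from C12. The forward acidolysis must not touch the C6–Cl bond or the enoate.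

22 to 21. The C10–H bond and the C1=C2 alkene are traced to a tetrasubstituted C1=C10 diester (one hydrogen moved from C10 to C2). That diester is what carbonylation delivers, and it has neither an acidic C10–H nor a reactive acceptor during the ring A work. The forward equilibrium must favour the conjugated C1=C2 isomer with the C10 ester equatorial.

21 to 20 to 19. The C6–Cl bond is cut to a C6–O bond of opposite configuration, and that to a C6 ketone. The cyclisation gives 6β-oxygen and the chloride is also 6β, so an oxidation, reduction and inverting substitution are needed; the ketone is required anyway to reach C8. The forward steps need hydride delivery from the β face and substitution at a hindered carbon, with the C8 oxygen capped so the two axial hydroxyls are distinguishable.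

19 to 18 to 16. The C8–O bond is cut back to the C7=C8 enone (through a C8–B bond). C8 had to stay unoxygenated in the cyclisation substrate, and conjugate addition is the way to reach it afterwards. The forward addition must come from the α face, anti to the C9 methyl, and must prefer the enone over the other alkenes.

16 to 14. The C6 carbonyl and the C7=C8 double bond are traced to the C6 carbinol. Because C5 is quaternary, dehydrogenation can only go towards C7, so no regiochemical demand arises.

14 to 13 to 12. The C1–C12 bond is cut. The ketone left by the cyclisation terminator sits exactly where the ester carbon must be attached. The forward steps need O-sulfonylation of the β-keto ester in the presence of a free hydroxyl, and a C11 ester that tolerates zerovalent palladium.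

12 to 11. The C4–C5 and C9–C10 bonds are cut. Both rings and the stereocentres C4, C5, C9 and C10 (with C6 carried over) collapse to an acyclic chain with one stereogenic unit, the epoxide. The forward step must be a clean bicyclisation with anti opening at C5 and C-capture at C10.

11 to 9 and 10. The C2–C3 bond is cut between an allylic electrophile and the terminal carbon of an acetoacetate. The forward alkylation must occur at the γ-carbon and leave the epoxide alone.

9 to 7 to 6. The C–Br bond is traced to the C–O bond of an allylic alcohol and its acetate; this is functional-group interchange only. The forward steps must avoid acid because of the epoxide.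

6 to 3 and 4. The bond between the epoxide-bearing CH2 and the vinyl carbon is cut. This builds the allyl branch on C5 without touching a stereocentre. The forward displacement must beat attack on the epoxide and on the allylic acetate.

3 to 2 to 1. The two epoxide C–O bonds are cut to an (E)-allylic alcohol, and its C–O bond to the (E)-methyl of 1. The hydroxyl that directs the asymmetric epoxidation is then the leaving group for the previous paragraph. The forward oxidation must select the distal alkene and its (E)-methyl group.

## Other disconnections considered

Alternative 1: The cut is the single bond C9–C10, with ring A taken back to an arene. The substrate is the phenol A2, in which C6 is the phenolic carbon, C9 the methyl-bearing para carbon, and the β-keto ester chain hangs from C4.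
- Forward step: a hypervalent iodine oxidant in a fluorinated alcohol would oxidise the phenol, and the enol carbon C10 would add to C9. This gives the cross-conjugated dienone A1 with quaternary C9 and ring B closed.
- In its favour: the substrate is short to make and has no stereocentre. A1 already contains the C6 carbonyl and the C7=C8 double bond, the oxidation pattern that the chosen route must build in steps 10 and 11. On this point the alternative is the better plan.
- Against it here:
  - only C9 and C10 are set, and C9 without internal control, so the absolute configuration would rest on a chiral aryl iodide catalyst acting on a carbon nucleophile at a substituted para position;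
  - the oxidant can attack the β-keto ester itself;
  - C5 stays sp2, so the quaternary centre, the C4 hydrogen and the trans fusion would all depend on one reductive allylation of the C4=C5 enone beside a second enone;
  - the chloride and the C11/C12 problem remain.
- Comparison: in structure it gives more oxidation but fewer stereocentres (two against four). In mechanism it is a polar attack on a flat cation with little facial bias, where the chosen cascade is stereospecific. Step economy should be about equal, the shorter substrate synthesis being paid back at C4/C5.

Alternative 2: The cut goes through ring B at C4–C9 and C1–C10 and opens both rings to the acyclic trienal A4. The diene is C1=C2–C3=C4, the dienophile is C9=C10 bearing the formyl group, and C5–C8 form the tether with C5, the C6 ketone and the C8 silyl ether in place.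
- Forward step: an alkylaluminium chloride would bind the aldehyde, and an endo intramolecular [4+2] cycloaddition would close ring B directly and ring A through the tether to give A3.
- In its favour: it is convergent. C4, C9 and C10 (and C1) arise in one step with the trans fusion. C5 and C8 arrive finished, C6 is already a ketone and C11 already an aldehyde, so neither the late ring A oxidation work nor the ester-to-aldehyde change is needed. On functional-group economy it is the better plan, and its longest linear sequence could be shorter.
- Against it here:
  - A4 needs an enantiopure acyclic quaternary C5 next to a ketone and a separate C8 carbinol;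
  - the dienophile is a β,β-disubstituted enal that must form quaternary C9, the slowest kind;
  - facial selectivity rests on the conformational bias of two remote centres;
  - the β-silyloxy ketone is exposed to the Lewis acid;
  - the new double bond lies at C2=C3 and must be moved to C1=C2 after C12 is oxidised, next to an epimerisable aldehyde;
  - the chlorination remains.
- Comparison: in structure it is equal in new stereocentres (four) and better matched in oxidation level. In mechanism the diastereofacial outcome of the cycloaddition is less predictable than anti opening plus chair folding. Total step count is probably similar, since what is saved after the key step is spent on A4.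

Alternative 3: The cut is the transannular bond C4–C9. The decalin is taken back to the ten-membered ring A6, which holds the (E)-C4=C5 alkene, the trans C8–C9 epoxide and the finished C1=C2 enoate with the protected C11 carbinol.
- Forward step: a boron Lewis acid would open the epoxide at tertiary C9, C4 would add across the ring with inversion at C9, and the C5 cation would lose a proton from C6 to give A5.
- In its favour: both rings and the C4/C9 trans relation come from one conformationally guided, stereospecific anti opening; on mechanism the two plans are equal. Ring B arrives complete, with C12 as the methyl ester and C11 at the alcohol level, so the diester differentiation is not needed. That is a real advantage.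
- Against it here:
  - a ten-membered ring with an (E)-alkene, a trans-epoxide and an enoate is long and uncertain to make enantiopure;
  - the C8 hydroxyl emerges β, epimeric to the target, and would need inversion at a hindered carbon;
  - the proton loss has three directions open;
  - the hardest part, quaternary C5 with methyl and allyl beside the C6 chloride, is not formed and would have to be built later from a trisubstituted alkene.
- Comparison: in structure it sets C4, C8 and C9 but leaves C5 and C6 open, which the chosen step sets directly. Step economy is clearly worse before the key step and no better after it.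

Key step: step 7

Remark on conventions: locants are those defined above; β is the face of the C9 methyl and α the opposite face; the SMILES in the compound list are definitive.

Remark on the key-step pair: the (2S,3S)-epoxide with the allyl group trans to the chain, inversion at C5 and retention at C6 reproduce the 5β-methyl/5α-allyl/6β-oxygen pattern of the target, so no stereochemical correction is needed.

Remark on the precursor design: the β-keto ester is carried as its tert-butyl ester, not as an allyl ester. An allyl carboxylate would be exposed to zerovalent palladium in the methoxycarbonylation and would bring a second terminal alkene into the metathesis. The tert-butyl ester is removed by acid together with the silyl ether and cleanly distinguishes C11 from the methyl ester C12. The bonds formed and the skeleton are unchanged.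

Step 1
Reactants: 1 geranyl acetate
Product: 2 (2E,6E)-8-hydroxy-3,7-dimethylocta-2,6-dien-1-yl acetate
Conditions: SeO2 (cat.), t-BuOOH (70% aq.), salicylic acid (cat.), CH2Cl2, 0 °C → rt
Reagents that add atoms: selenium dioxide, O=[Se]=O (oxygen carrier); tert-butyl hydroperoxide, CC(C)(C)OO (terminal oxidant)
Why: Allylic oxidation with SeO2 (ene reaction, then [2,3]-sigmatropic shift) attacks the electron-richer distal trisubstituted alkene, the proximal one being deactivated by the allylic acetate, and takes the (E)-methyl group; t-BuOOH turns selenium over and holds the oxidation largely at the alcohol level.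

Step 2
Reactants: 2 (2E,6E)-8-hydroxy-3,7-dimethylocta-2,6-dien-1-yl acetate
Product: 3 (2E)-5-[(2S,3S)-3-(hydroxymethyl)-3-methyloxiran-2-yl]-3-methylpent-2-en-1-yl acetate
Conditions: Ti(OiPr)4 (10 mol%), L-(+)-diethyl tartrate (12 mol%), t-BuOOH, 4 Å molecular sieves, CH2Cl2, −20 °C
Reagents that add atoms: tert-butyl hydroperoxide, CC(C)(C)OO
Why: Sharpless asymmetric epoxidation of the 2-methyl (E)-allylic alcohol; with L-(+)-tartrate the titanium-bound peroxide is delivered to the face that gives the (2S,3S)-epoxide, and the other alkene, which has no free hydroxyl to bind titanium, stays.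

Step 3
Reactants: 3 (2E)-5-[(2S,3S)-3-(hydroxymethyl)-3-methyloxiran-2-yl]-3-methylpent-2-en-1-yl acetate; 4 vinylmagnesium bromide
Product: 6 (2E)-3-methyl-5-[(2S,3S)-3-methyl-3-(prop-2-en-1-yl)oxiran-2-yl]pent-2-en-1-yl acetate, via epoxy triflate 5 (not isolated)
Conditions: Tf2O, 2,6-lutidine, CH2Cl2, −78 °C; cold aqueous wash; then 4 (2.5 equiv), CuI (10 mol%), THF, −78 → −40 °C
Reagents that add atoms: trifluoromethanesulfonic anhydride, O=S(=O)(OS(=O)(=O)C(F)(F)F)C(F)(F)F (its atoms stay only in intermediate 5; the vinyl carbons come from reactant 4)
Why: Copper-catalysed Grignard coupling: the primary triflate beside the epoxide is displaced (SN2) by the vinylcopper species at −78 °C, faster than the allylic acetate or the trisubstituted epoxide can react; no stereocentre is touched, so the allyl group ends trans to the chain on the (S,S)-epoxide.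

Step 4
Reactants: 6 (2E)-3-methyl-5-[(2S,3S)-3-methyl-3-(prop-2-en-1-yl)oxiran-2-yl]pent-2-en-1-yl acetate
Product: 7 (2E)-3-methyl-5-[(2S,3S)-3-methyl-3-(prop-2-en-1-yl)oxiran-2-yl]pent-2-en-1-ol
Conditions: K2CO3 (0.2 equiv), MeOH, 0 °C → rt
Reagents that add atoms: none
Why: Base-catalysed transesterification of the acetate with methanol; the trisubstituted epoxide has no neighbouring hydroxyl and is inert to methoxide at this temperature.

Step 5
Reactants: 7 (2E)-3-methyl-5-[(2S,3S)-3-methyl-3-(prop-2-en-1-yl)oxiran-2-yl]pent-2-en-1-ol
Product: 9 (2S,3S)-3-[(3E)-5-bromo-3-methylpent-3-en-1-yl]-2-methyl-2-(prop-2-en-1-yl)oxirane, via allylic mesylate 8 (not isolated)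
Conditions: MsCl, Et3N, CH2Cl2, −40 °C; then LiBr, THF, −40 → 0 °C
Reagents that add atoms: lithium bromide, [Li+].[Br-]; methanesulfonyl chloride, CS(=O)(=O)Cl (its atoms stay only in intermediate 8)
Why: Mesylation and in situ SN2 displacement by bromide at the primary allylic carbon keep the (E)-alkene and avoid acid, which the epoxide would not tolerate.

Step 6
Reactants: 9 (2S,3S)-3-[(3E)-5-bromo-3-methylpent-3-en-1-yl]-2-methyl-2-(prop-2-en-1-yl)oxirane; 10 tert-butyl acetoacetate
Product: 11 tert-butyl (6E)-7-methyl-9-[(2S,3S)-3-methyl-3-(prop-2-en-1-yl)oxiran-2-yl]-3-oxonon-6-enoate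
Conditions: 10 (2 equiv), NaH, THF, 0 °C; n-BuLi, 0 °C; then 9, 0 °C; aq. NH4Cl
Reagents that add atoms: none
Why: γ-Alkylation of the acetoacetate dianion: the more basic terminal carbanion attacks the primary allylic bromide (SN2) and leaves the epoxide alone; the tert-butyl ester is the spectator that later lets acid tell C11 from the methyl ester C12.

Step 7
Reactants: 11 tert-butyl (6E)-7-methyl-9-[(2S,3S)-3-methyl-3-(prop-2-en-1-yl)oxiran-2-yl]-3-oxonon-6-enoate
Product: 12 trans-decalin β-keto ester (C1 ketone, 10β-CO2t-Bu, 6β-OH, 5β-methyl, 5α-allyl, 9β-methyl, 4α-H)
Conditions: MeAlCl2 (3 equiv), CH2Cl2, −78 °C; Et3N–MeOH quench at −78 °C, aq. NaHCO3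
Reagents that add atoms: none
Why: MeAlCl2 first turns the β-keto ester into its chloroaluminium enolate (methane is lost) and a further equivalent binds the epoxide oxygen; the C5–O bond then ionises toward the tertiary carbon while C4 of the (E)-alkene attacks C5 from the side opposite the oxygen, and the resulting tertiary C9 cation is captured by the enolate carbon C10. The closest known reaction type is the Lewis-acid epoxy-polyene (oxidosqualene-like) bicyclisation ended by a β-dicarbonyl nucleophile. Ring A closes in the 6-endo mode with respect to both the alkene and the epoxide (both alkene carbons and both epoxide carbons lie in the ring, the oxygen staying outside on C6); ring B closes by attack of the enolate carbon on the cation with both enol carbons inside the six-membered ring, whereas O-attack would require an eight-membered ring. C5 is set by stereospecific inversion of the Sharpless-derived epoxide carbon (methyl β, allyl α, because the allyl group is trans to the chain on the epoxide); C6 keeps its C–O bond and is therefore β and equatorial; C4 and C9 follow from the chair–chair array of the (E)-alkene with antiperiplanar addition across it (4α-H, 9β-methyl, trans fusion), the chair being the one that holds the C6–O bond equatorial; C10 settles with the ester equatorial (β) through the enol. The selectivity needed is complete bicyclisation over elimination or rearrangement of the C5 or C9 cation: it is secured by the nucleophilicity of the trisubstituted alkene and of the aluminium enolate, by the monosubstituted allyl alkene being too poor a nucleophile to compete, and by the absence of oxygen at C8, which removes the hydride-shift escape of the C9 cation. The tert-butyl ester should survive as the chelated enolate at −78 °C when the quench is cold and basic.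

Step 8
Reactants: 12 trans-decalin β-keto ester (C1 ketone, 10β-CO2t-Bu, 6β-OH)
Product: 13 C1 enol triflate (C1=C10, OTf on C1, CO2t-Bu on C10, 6β-OH)
Conditions: NaH (1.05 equiv), PhNTf2, THF, 0 °C → rt; aq. NH4Cl
Reagents that add atoms: N-phenylbis(trifluoromethanesulfonimide), O=S(=O)(N(c1ccccc1)S(=O)(=O)C(F)(F)F)C(F)(F)F
Why: O-Sulfonylation of the sodium enolate of the β-keto ester; one equivalent of base deprotonates only the far more acidic β-dicarbonyl, so the hindered C6 hydroxyl stays free, and the C10 stereocentre is given up deliberately (it is reset in step 15).

Step 9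
Reactants: 13 C1 enol triflate (C1=C10, OTf on C1, CO2t-Bu on C10, 6β-OH)
Product: 14 C1=C10 diester (CO2Me on C1, CO2t-Bu on C10, 6β-OH)
Conditions: Pd(OAc)2 (5 mol%), Ph2P(CH2)3PPh2 (6 mol%), CO (1 atm), MeOH, Et3N, DMF, 50 °C
Reagents that add atoms: carbon monoxide, [C-]#[O+]; methanol, CO
Why: Palladium-catalysed methoxycarbonylation: oxidative addition of the vinyl triflate to zerovalent palladium, CO insertion and methanolysis of the acylpalladium species; the tert-butyl ester, the free hydroxyl and the terminal alkene are spectators.

Step 10
Reactants: 14 C1=C10 diester (CO2Me on C1, CO2t-Bu on C10, 6β-OH)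
Product: 16 C7=C8 enone (C6 ketone) of the C1=C10 diester, via C6 ketone 15 (not isolated)
Conditions: IBX (3.5 equiv), DMSO, rt → 75 °C
Reagents that add atoms: none
Why: IBX oxidises the secondary alcohol to the ketone and, on warming, dehydrogenates it through its enol; only C7 can enolise because C5 is quaternary, so the C7=C8 enone is the only possible outcome, and the tetrasubstituted diester has no enolisable position.

Step 11
Reactants: 16 C7=C8 enone (C6 ketone) of the C1=C10 diester
Product: 18 8α-hydroxy C6 ketone of the C1=C10 diester, via C8 pinacol boronate 17 (not isolated)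
Conditions: CuCl (10 mol%), NaOt-Bu (15 mol%), (2-Ph2PC6H4)2O (10 mol%), B2pin2, MeOH, THF, rt; then NaBO3·4H2O, THF–H2O, rt
Reagents that add atoms: sodium perborate, [Na+].[O-]OB=O; bis(pinacolato)diboron, CC1(C)OB(OC1(C)C)B1OC(C)(C)C(C)(C)O1 (its atoms stay only in intermediate 17)
Why: Copper-catalysed conjugate borylation followed by oxidation of C–B to C–O with retention: the copper boryl adds to C8 axially from the α face, anti to the axial C9 methyl, which sets the 8α-hydroxyl; the tetrasubstituted diester alkene and the unactivated terminal alkene are far poorer acceptors than the enone.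

Step 12
Reactants: 18 8α-hydroxy C6 ketone of the C1=C10 diester
Product: 19 8α-triethylsilyloxy C6 ketone of the C1=C10 diester
Conditions: Et3SiOTf, 2,6-lutidine, CH2Cl2, −78 °C
Reagents that add atoms: triethylsilyl trifluoromethanesulfonate, CC[Si](CC)(CC)OS(=O)(=O)C(F)(F)F
Why: Silylation with the silyl triflate and a hindered base caps the axial hydroxyl at low temperature without β-elimination and without touching the tert-butyl ester; it keeps the two axial oxygens distinguishable for the chlorination.

Step 13
Reactants: 19 8α-triethylsilyloxy C6 ketone of the C1=C10 diester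
Product: 20 6α-hydroxy 8α-triethylsilyloxy C1=C10 diester
Conditions: LiBH(s-Bu)3, THF, −78 °C; H2O quench at −78 °C
Reagents that add atoms: none
Why: The bulky hydride attacks the C6 ketone from the equatorial β side, because the axial α trajectory is blocked by the syn-axial C8 silyloxy group and C4–H, and gives the axial 6α-alcohol; the cold quench prevents silyl migration between the syn-diaxial oxygens.

Step 14
Reactants: 20 6α-hydroxy 8α-triethylsilyloxy C1=C10 diester
Product: 21 6β-chloro 8α-triethylsilyloxy C1=C10 diester
Conditions: PPh3, CCl4, 2,6-lutidine, MeCN, 60 °C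
Reagents that add atoms: carbon tetrachloride, ClC(Cl)(Cl)Cl
Why: Appel chlorination: the alkoxyphosphonium salt of the axial alcohol is displaced by chloride with inversion (SN2), which puts chlorine in the equatorial β position; the hindered base keeps the medium free of HCl so that the silyl ether and the tert-butyl ester survive.

Step 15
Reactants: 21 6β-chloro 8α-triethylsilyloxy C1=C10 diester
Product: 22 6β-chloro 8α-triethylsilyloxy C1=C2 diester (CO2Me on C1, 10β-CO2t-Bu, 10α-H)
Conditions: KOt-Bu (0.3 equiv), t-BuOH–THF, 0 °C → rt
Reagents that add atoms: none
Why: Base-catalysed equilibration through the extended ester enolate (deprotonation at C2, γ to the C11 carbonyl, and reprotonation at C10) moves the alkene into the trisubstituted C1=C2 position conjugated with the methyl ester and relieves the strain of the tetrasubstituted diester beside quaternary C9, the usual behaviour of such ring-fused 1,2-diesters. C10 is set under thermodynamic control with the ester equatorial (β), the axial α position being blocked by the syn-axial C8 silyloxy group; the equatorial chloride has no antiperiplanar hydrogen and cannot eliminate.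

Step 16
Reactants: 22 6β-chloro 8α-triethylsilyloxy C1=C2 diester (CO2Me on C1, 10β-CO2t-Bu)
Product: 23 6β-chloro-8α-hydroxy 10β-carboxylic acid with the C1=C2 methyl ester
Conditions: CF3CO2H–CH2Cl2 (1:4), H2O (trace), 0 °C → rt
Reagents that add atoms: none
Why: Acidolysis: the tert-butyl ester ionises to the acid and isobutene and the triethylsilyl ether is cleaved in the same operation, while the methyl ester, the secondary chloride and the unactivated alkene are stable; lactonisation cannot occur because the 8α-oxygen cannot reach the 10β-carboxyl.

Step 17
Reactants: 23 6β-chloro-8α-hydroxy 10β-carboxylic acid with the C1=C2 methyl ester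
Product: 24 S-ethyl 10β-thioester (6β-Cl, 8α-OH, C1=C2 methyl ester, 5α-allyl)
Conditions: EtSH, EDC·HCl, DMAP (cat.), CH2Cl2, 0 °C → rt
Reagents that add atoms: ethanethiol, CCS
Why: Steglich-type carbodiimide coupling with the thiol gives the thioester; the hindered axial C8 hydroxyl does not compete, and C11 is never taken down to an alcohol that would lactonise onto C12.

Step 18
Reactants: 24 S-ethyl 10β-thioester (6β-Cl, 8α-OH, C1=C2 methyl ester, 5α-allyl); 25 2-methylbut-3-en-2-ol
Product: 26 S-ethyl 10β-thioester with the (E)-4-hydroxy-4-methylpent-2-enyl chain on C5
Conditions: second-generation Grubbs catalyst (H2IMes)(PCy3)Cl2Ru=CHPh (5 mol%), 25 (10 equiv), CH2Cl2, 40 °C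
Reagents that add atoms: none
Why: Olefin cross-metathesis of the monosubstituted allyl alkene with the tertiary allylic alcohol in excess; the bulky carbinol partner homodimerises slowly and gives the (E)-alkene, and the electron-poor trisubstituted C1=C2 enoate is inert to the ruthenium carbene.

Step 19
Reactants: 26 S-ethyl 10β-thioester with the (E)-4-hydroxy-4-methylpent-2-enyl chain on C5
Product: 27 target, methyl (4R,5S,6S,8S,9S,10R)-6-chloro-10-formyl-8-hydroxy-5-[(2E)-4-hydroxy-4-methylpent-2-enyl]-5,9-dimethyl-trans-octalin-1-carboxylate with the C1=C2 double bond (locants as defined)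
Conditions: Et3SiH, Pd/C (10% Pd), acetone, rt
Reagents that add atoms: none
Why: Fukuyama reduction: oxidative addition of the C–S bond to palladium, hydride transfer from the silane and reductive elimination give the aldehyde directly and leave the methyl ester, the chloride and the hydroxyls untouched. The neutral conditions avoid epimerisation at C10, and the hindered (E)-disubstituted alkene is the alkene least exposed to adventitious hydrogenation.

Compound list

1 | geranyl acetate | CC(C)=CCC/C(C)=C/COC(C)=O | starting material
2 | (2E,6E)-8-hydroxy-3,7-dimethylocta-2,6-dien-1-yl acetate | OC/C(C)=C/CC/C(C)=C/COC(C)=O | intermediate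
3 | (2E)-5-[(2S,3S)-3-(hydroxymethyl)-3-methyloxiran-2-yl]-3-methylpent-2-en-1-yl acetate | OC[C@]1(C)O[C@H]1CC/C(C)=C/COC(C)=O | intermediate
4 | vinylmagnesium bromide | C=C[Mg]Br | starting material
5 | [(2S,3S)-3-[(3E)-5-acetoxy-3-methylpent-3-en-1-yl]-2-methyloxiran-2-yl]methyl trifluoromethanesulfonate (formed in the flask, not isolated) | FC(F)(F)S(=O)(=O)OC[C@]1(C)O[C@H]1CC/C(C)=C/COC(C)=O | intermediate
6 | (2E)-3-methyl-5-[(2S,3S)-3-methyl-3-(prop-2-en-1-yl)oxiran-2-yl]pent-2-en-1-yl acetate | C=CC[C@]1(C)O[C@H]1CC/C(C)=C/COC(C)=O | intermediate
7 | (2E)-3-methyl-5-[(2S,3S)-3-methyl-3-(prop-2-en-1-yl)oxiran-2-yl]pent-2-en-1-ol | C=CC[C@]1(C)O[C@H]1CC/C(C)=C/CO | intermediate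
8 | (2E)-3-methyl-5-[(2S,3S)-3-methyl-3-(prop-2-en-1-yl)oxiran-2-yl]pent-2-en-1-yl methanesulfonate (formed in the flask, not isolated) | C=CC[C@]1(C)O[C@H]1CC/C(C)=C/COS(C)(=O)=O | intermediate
9 | (2S,3S)-3-[(3E)-5-bromo-3-methylpent-3-en-1-yl]-2-methyl-2-(prop-2-en-1-yl)oxirane | C=CC[C@]1(C)O[C@H]1CC/C(C)=C/CBr | intermediate
10 | tert-butyl acetoacetate | CC(=O)CC(=O)OC(C)(C)C | starting material
11 | tert-butyl (6E)-7-methyl-9-[(2S,3S)-3-methyl-3-(prop-2-en-1-yl)oxiran-2-yl]-3-oxonon-6-enoate (cyclisation precursor) | C=CC[C@]1(C)O[C@H]1CC/C(C)=C/CCC(=O)CC(=O)OC(C)(C)C | intermediate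
12 | trans-decalin β-keto ester: C1 ketone, 10β-CO2t-Bu, 6β-OH, 5β-methyl, 5α-allyl, 9β-methyl, 4α-H | O=C1CC[C@H]2[C@](C)(CC=C)[C@@H](O)CC[C@]2(C)[C@H]1C(=O)OC(C)(C)C | intermediate
13 | C1 enol triflate: C1=C10, OTf on C1, CO2t-Bu on C10, 6β-OH | C1(OS(=O)(=O)C(F)(F)F)CC[C@H]2[C@](C)(CC=C)[C@@H](O)CC[C@]2(C)C=1C(=O)OC(C)(C)C | intermediate
14 | C1=C10 diester: CO2Me on C1, CO2t-Bu on C10, 6β-OH | C1(C(=O)OC)CC[C@H]2[C@](C)(CC=C)[C@@H](O)CC[C@]2(C)C=1C(=O)OC(C)(C)C | intermediate
15 | C6 ketone of the C1=C10 diester (formed in the flask, not isolated) | C1(C(=O)OC)CC[C@H]2[C@](C)(CC=C)C(=O)CC[C@]2(C)C=1C(=O)OC(C)(C)C | intermediate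
16 | C7=C8 enone (C6 ketone) of the C1=C10 diester | C1(C(=O)OC)CC[C@H]2[C@](C)(CC=C)C(=O)C=C[C@]2(C)C=1C(=O)OC(C)(C)C | intermediate
17 | 8α-(pinacolboryl) C6 ketone of the C1=C10 diester (formed in the flask, not isolated) | C1(C(=O)OC)CC[C@H]2[C@](C)(CC=C)C(=O)C[C@H](B3OC(C)(C)C(C)(C)O3)[C@]2(C)C=1C(=O)OC(C)(C)C | intermediate
18 | 8α-hydroxy C6 ketone of the C1=C10 diester | C1(C(=O)OC)CC[C@H]2[C@](C)(CC=C)C(=O)C[C@H](O)[C@]2(C)C=1C(=O)OC(C)(C)C | intermediate
19 | 8α-triethylsilyloxy C6 ketone of the C1=C10 diester | C1(C(=O)OC)CC[C@H]2[C@](C)(CC=C)C(=O)C[C@H](O[Si](CC)(CC)CC)[C@]2(C)C=1C(=O)OC(C)(C)C | intermediate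
20 | 6α-hydroxy 8α-triethylsilyloxy C1=C10 diester | C1(C(=O)OC)CC[C@H]2[C@](C)(CC=C)[C@H](O)C[C@H](O[Si](CC)(CC)CC)[C@]2(C)C=1C(=O)OC(C)(C)C | intermediate
21 | 6β-chloro 8α-triethylsilyloxy C1=C10 diester | C1(C(=O)OC)CC[C@H]2[C@](C)(CC=C)[C@@H](Cl)C[C@H](O[Si](CC)(CC)CC)[C@]2(C)C=1C(=O)OC(C)(C)C | intermediate
22 | 6β-chloro 8α-triethylsilyloxy C1=C2 diester: CO2Me on C1, 10β-CO2t-Bu, 10α-H | COC(=O)C1=CC[C@H]2[C@](C)(CC=C)[C@@H](Cl)C[C@H](O[Si](CC)(CC)CC)[C@]2(C)[C@H]1C(=O)OC(C)(C)C | intermediate
23 | 6β-chloro-8α-hydroxy 10β-carboxylic acid with the C1=C2 methyl ester and 5α-allyl | COC(=O)C1=CC[C@H]2[C@](C)(CC=C)[C@@H](Cl)C[C@H](O)[C@]2(C)[C@H]1C(=O)O | intermediate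
24 | S-ethyl 10β-thioester of 23 | COC(=O)C1=CC[C@H]2[C@](C)(CC=C)[C@@H](Cl)C[C@H](O)[C@]2(C)[C@H]1C(=O)SCC | intermediate
25 | 2-methylbut-3-en-2-ol | CC(C)(O)C=C | starting material
26 | S-ethyl 10β-thioester with the (E)-4-hydroxy-4-methylpent-2-enyl chain on C5 | COC(=O)C1=CC[C@H]2[C@](C)(C/C=C/C(C)(C)O)[C@@H](Cl)C[C@H](O)[C@]2(C)[C@H]1C(=O)SCC | intermediate
27 | target (CNP0167913.1) | COC(=O)C1=CC[C@H]2[C@](C)(C/C=C/C(C)(C)O)[C@@H](Cl)C[C@H](O)[C@]2(C)[C@H]1C=O | target

Total step count: 19. Longest linear sequence: 19 steps from 1; compounds 4, 10 and 25 are commercial and enter directly.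

Steps least certain to work

Step 7 (key step).
- Most likely to go wrong: the cascade stops half-way (proton loss from the C9 cation after closure of ring A only), or the activated epoxide rearranges by hydride shift to a carbonyl compound before the alkene engages. The β-dicarbonyl may also tie up the Lewis acid, and the tert-butyl ester may be partly cleaved if the mixture warms before the quench.
- Fallback: setting out from 11, the β-keto ester is first converted (t-BuMe2SiOTf, Et3N, CH2Cl2, −78 °C) into the silyl enol ether tert-butyl (2Z,6E)-3-(tert-butyldimethylsilyloxy)-7-methyl-9-[(2S,3S)-3-methyl-3-(prop-2-en-1-yl)oxiran-2-yl]nona-2,6-dienoate F1. This is a stronger, non-chelating carbon terminator of the kind used in epoxy-polyene cyclisations. MeAlCl2 at −90 °C then only has to activate the epoxide; the silyl oxocarbenium ion formed on capture of the C9 cation loses silicon on work-up, and the route is rejoined at 12.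

Step 14.
- Most likely to go wrong: substitution loses to elimination towards C7 (the axial leaving group is antiperiplanar to the axial C7 hydrogen) or to migration of the antiperiplanar C5 methyl, because chloride must approach a neopentyl-type carbon past the syn C5 methyl.
- Fallback (retention in place of inversion): setting out from 18, hydroxyl-directed reduction with Me4NBH(OAc)3 (MeCN–AcOH, −20 °C; internal hydride delivery from the 8α-oxygen to the α face of C6) should give the 6β,8α-diol of the C1=C10 diester F2. The more accessible equatorial 6β-hydroxyl reacts with SOCl2 (1 equiv, CH2Cl2, −78 °C) to give the 6β-chlorosulfite F3. With catalytic TiCl4 at 0 °C this collapses by front-side delivery of chloride with loss of SO2, the known stereoretentive chlorination of cyclic secondary chlorosulfites, to the 6β-chloro-8α-alcohol F4. Silylation with Et3SiOTf and 2,6-lutidine rejoins the route at 21.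

Step 3.
- Most likely to go wrong: decomposition of the epoxy triflate before coupling, competing attack of the organometallic on the allylic acetate, or opening of the epoxide by magnesium halide.
- Fallback: setting out from 2, the allylic alcohol is converted into (2E,6E)-8-bromo-3,7-dimethylocta-2,6-dien-1-yl acetate F5 (CBr4, PPh3, CH2Cl2, 0 °C). Stille coupling with tributyl(vinyl)stannane (Pd2(dba)3, AsPh3, THF, 50 °C; the allylic bromide adds to zerovalent palladium much faster than the allylic acetate) gives the skipped triene (2E,6E)-3,7-dimethyldeca-2,6,9-trien-1-yl acetate F6. Shi epoxidation (L-fructose-derived ketone catalyst, KHSO5, K2CO3, MeCN–dimethoxymethane–H2O, 0 °C) of the electron-rich 6,7-alkene, which should be preferred over the acetate-deactivated 2,3-alkene and the vinyl group, rejoins the route at 6. The ketone enantiomer is chosen by the spiro transition-state model to give the (S,S)-epoxide.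

Step 15.
- Most likely to go wrong: the equilibration stalls or stops at an unfavourable ratio, protonation at C10 gives some of the axial epimer, or the silyl ether is lost and the axial epimer is then drained by lactonisation onto the 8α-oxygen.
- Fallback: setting out from 21, the acidolysis is done first (CF3CO2H–CH2Cl2) to give the 6β-chloro-8α-hydroxy C1=C10 half-ester acid F7, which is coupled with EtSH (EDC·HCl, DMAP) to the C1=C10 S-ethyl thioester F8. The thioester acidifies the C2 hydrogens more strongly, so a mild amine base (DBU, CH2Cl2, rt) should suffice to move the alkene to C1=C2 with the thioester equatorial, rejoining the route at 24.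

Step 19.
- Most likely to go wrong: slow reduction of the hindered thioester, with competing hydrogenation or migration of the side-chain alkene on the palladium surface.
- Fallback: setting out from 23, the acid is converted into the Weinreb amide F9 (MeNHOMe·HCl, EDC·HCl, i-Pr2NEt, CH2Cl2). Cross-metathesis with 25 under the conditions of step 18 gives the side-chain-extended Weinreb amide F10. Reduction with Cp2Zr(H)Cl (excess, THF, rt), which takes tertiary amides to aldehydes in the presence of esters and is faster on the amide than on a hindered internal alkene, arrives at 27.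

## Further compounds

F1 | step 7 | tert-butyl (2Z,6E)-3-(tert-butyldimethylsilyloxy)-7-methyl-9-[(2S,3S)-3-methyl-3-(prop-2-en-1-yl)oxiran-2-yl]nona-2,6-dienoate | C=CC[C@]1(C)O[C@H]1CC/C(C)=C/CC/C(O[Si](C)(C)C(C)(C)C)=C/C(=O)OC(C)(C)C
F2 | step 14 | 6β,8α-diol of the C1=C10 diester | C1(C(=O)OC)CC[C@H]2[C@](C)(CC=C)[C@@H](O)C[C@H](O)[C@]2(C)C=1C(=O)OC(C)(C)C
F3 | step 14 | 6β-chlorosulfite of the 8α-hydroxy C1=C10 diester | C1(C(=O)OC)CC[C@H]2[C@](C)(CC=C)[C@@H](OS(=O)Cl)C[C@H](O)[C@]2(C)C=1C(=O)OC(C)(C)C
F4 | step 14 | 6β-chloro-8α-hydroxy C1=C10 diester | C1(C(=O)OC)CC[C@H]2[C@](C)(CC=C)[C@@H](Cl)C[C@H](O)[C@]2(C)C=1C(=O)OC(C)(C)C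
F5 | step 3 | (2E,6E)-8-bromo-3,7-dimethylocta-2,6-dien-1-yl acetate | BrC/C(C)=C/CC/C(C)=C/COC(C)=O
F6 | step 3 | (2E,6E)-3,7-dimethyldeca-2,6,9-trien-1-yl acetate | C=CC/C(C)=C/CC/C(C)=C/COC(C)=O
F7 | step 15 | 6β-chloro-8α-hydroxy C1=C10 half-ester acid (CO2Me on C1, CO2H on C10) | C1(C(=O)OC)CC[C@H]2[C@](C)(CC=C)[C@@H](Cl)C[C@H](O)[C@]2(C)C=1C(=O)O
F8 | step 15 | 6β-chloro-8α-hydroxy C1=C10 S-ethyl thioester (CO2Me on C1, COSEt on C10) | C1(C(=O)OC)CC[C@H]2[C@](C)(CC=C)[C@@H](Cl)C[C@H](O)[C@]2(C)C=1C(=O)SCC
F9 | step 19 | N-methoxy-N-methyl 10β-carboxamide of 23 | COC(=O)C1=CC[C@H]2[C@](C)(CC=C)[C@@H](Cl)C[C@H](O)[C@]2(C)[C@H]1C(=O)N(C)OC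
F10 | step 19 | N-methoxy-N-methyl 10β-carboxamide with the (E)-4-hydroxy-4-methylpent-2-enyl chain on C5 | COC(=O)C1=CC[C@H]2[C@](C)(C/C=C/C(C)(C)O)[C@@H](Cl)C[C@H](O)[C@]2(C)[C@H]1C(=O)N(C)OC
A1 | alternative 1 | bicyclic cross-conjugated cyclohexadienone allyl β-keto ester | C=CCOC(=O)[C@H]1C(=O)CCC2=C(C)C(=O)C=C[C@]12C
A2 | alternative 1 | allyl 5-(3-hydroxy-2,6-dimethylphenyl)-3-oxopentanoate | C=CCOC(=O)CC(=O)CCc1c(C)ccc(O)c1C
A3 | alternative 2 | trans-fused octalin aldehyde (C2=C3, 1β-CH2OPMB, 10β-CHO, C6 ketone, 8α-OTBS, 5α-allyl) | COc1ccc(COC[C@H]2C=C[C@H]3[C@](C)(CC=C)C(=O)C[C@H](O[Si](C)(C)C(C)(C)C)[C@]3(C)[C@H]2C=O)cc1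
A4 | alternative 2 | acyclic (E,E)-dienyl (E)-enal with quaternary C5, C6 ketone and C8 silyl ether | COc1ccc(COC/C=C/C=C/[C@](C)(CC=C)C(=O)C[C@H](O[Si](C)(C)C(C)(C)C)/C(C)=C/C=O)cc1
A5 | alternative 3 | 8β-hydroxy trans-octalin methyl ester (C1=C2, C5=C6, 10β-CH2OTBS) | COC(=O)C1=CC[C@H]2C(C)=CC[C@@H](O)[C@]2(C)[C@H]1CO[Si](C)(C)C(C)(C)C
A6 | alternative 3 | ten-membered (E,E)-dienoate with the trans C8–C9 epoxide and the C10 silyloxymethyl group | COC(=O)/C1=C/C/C=C(C)/CC[C@H]2O[C@]2(C)[C@H]1CO[Si](C)(C)C(C)(C)C
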